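**Retrosynthetic overview**

Numbering used: C1 quaternary fusion carbon (methyl), C2/C3 ring CH2, C4 isopropyl carbinol, C5 fusion CH, C6 ester carbinol, C7 CH2, C8 methyl-bearing alkene carbon, C9 alkene CH, C10 ketone. The strategy rests on the C7–C8(Me)–C9 arc of the seven-membered ring: it lies between the two oxygen-bearing carbons C6 and C10, so it is a 2-methylenepropane-1,3-diyl unit joining two carbonyl carbons.
Target ⇒ dihydroxy enone + 3,4,5-trimethoxybenzoyl chloride (ester last); dihydroxy enone ⇒ methylene triol by masking the C4-OH/C6-OH pair as a boronate, oxidising C10 and moving the alkene into conjugation.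
Methylene triol ⇒ trans C6,C10 dialdehyde with free C4-OH + 3-chloro-2-(chloromethyl)prop-1-ene (C6–C7 and C9–C10; the seven-membered ring is closed last, onto the finished cyclopentane).
Dialdehyde ⇒ bis-acetal carbinol ⇒ 3-(dimethoxymethyl)cyclopentenone (conjugate methylation sets C1, enolate formylation makes C5–C6, isopropyl addition sets C4) ⇒ 2,2-dimethoxyacetaldehyde + methyl vinyl ketone (five-membered ring first).

Key step: step 7

Remark: the ligand antipode in step 3 is assumed to be chosen so that C1 forms as (S); the C10 carbinol of 12 is carried as both epimers because it becomes the ketone.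

**Route**

Step 1
Reactants: 1 2,2-dimethoxyacetaldehyde; 2 methyl vinyl ketone
Product: 3 1,1-dimethoxyhexane-2,5-dione
Conditions: 3-benzyl-5-(2-hydroxyethyl)-4-methylthiazolium chloride (10 mol %), Et3N, EtOH, 75 °C
Reagents that add atoms: none
Why: Stetter reaction, in which the thiazolylidene converts the aldehyde of 1 into an acyl anion equivalent that adds 1,4 to 2, as is usual for aliphatic aldehydes and methyl vinyl ketone; no stereocentre is formed.

Step 2
Reactants: 3 1,1-dimethoxyhexane-2,5-dione
Product: 4 3-(dimethoxymethyl)cyclopent-2-en-1-one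
Conditions: KOH (cat.), MeOH/H2O, 60 °C
Reagents that add atoms: none
Why: Intramolecular aldol condensation of a 1,4-diketone, in which only attack of the methyl ketone enolate on the acetal-bearing ketone can dehydrate to a conjugated cyclopentenone, so the reversible aldol steps should funnel to 4 while the base-stable acetal survives.

Step 3
Reactants: 4 3-(dimethoxymethyl)cyclopent-2-en-1-one
Product: 6 (S)-{[3-(dimethoxymethyl)-3-methylcyclopent-1-en-1-yl]oxy}triethylsilane, via dimethylaluminium enolate 5 (not isolated)
Conditions: Me3Al, Cu(OTf)2 (5 mol %), chiral NHC–Ag complex (2.5 mol %), THF, −78 °C; then Et3SiOTf, −78 °C; Et3N, aq. NaHCO3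
Reagents that add atoms: trimethylaluminium C[Al](C)C; triethylsilyl trifluoromethanesulfonate CC[Si](CC)(CC)OS(=O)(=O)C(F)(F)F
Why: Copper-catalysed asymmetric conjugate addition of trimethylaluminium to a β-substituted cyclopentenone should set the quaternary C1 centre (S) under ligand control, and O-silylation of the regiodefined aluminium enolate at −78 °C in THF fixes the C4–C5 enol ether faster than the hindered acetal can be ionised.

Step 4
Reactants: 6 (S)-{[3-(dimethoxymethyl)-3-methylcyclopent-1-en-1-yl]oxy}triethylsilane
Product: 7 (2S,3S)-2,3-bis(dimethoxymethyl)-3-methylcyclopentan-1-one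
Conditions: HC(OMe)3 (excess), TMSOTf (10 mol %), CH2Cl2, −78 °C; Et3N quench
Reagents that add atoms: trimethyl orthoformate COC(OC)OC
Why: Mukaiyama-type addition of the silyl enol ether to the dimethoxycarbenium ion from the orthoester forms C5–C6 anti to the larger C1 substituent (the dimethoxymethyl group), giving the trans diacetal, which is also the thermodynamic epimer at the enolisable C5.

Step 5
Reactants: 7 (2S,3S)-2,3-bis(dimethoxymethyl)-3-methylcyclopentan-1-one
Product: 8 (1R,2R,3S)-2,3-bis(dimethoxymethyl)-3-methyl-1-(propan-2-yl)cyclopentan-1-ol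
Conditions: i-PrMgCl, anhydrous CeCl3, THF, −78 → 0 °C; aq. NH4Cl
Reagents that add atoms: isopropylmagnesium chloride CC(C)[Mg]Cl
Why: Organocerium 1,2-addition (Imamoto conditions) suppresses enolisation and β-hydride reduction of the hindered ketone, and the isopropyl group should enter from the ring face opposite the adjacent C5 substituent, placing the C4 hydroxyl cis to C6.

Step 6
Reactants: 8 (1R,2R,3S)-2,3-bis(dimethoxymethyl)-3-methyl-1-(propan-2-yl)cyclopentan-1-ol
Product: 9 (1S,2R,3R)-3-hydroxy-1-methyl-3-(propan-2-yl)cyclopentane-1,2-dicarbaldehyde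
Conditions: 10% aq. oxalic acid on SiO2, CH2Cl2, rt; filtered and used crude at once
Reagents that add atoms: water O
Why: Mild heterogeneous acid hydrolysis of the two dimethyl acetals should release both aldehydes without dehydrating the tertiary aldol, and C5 holds its configuration because the formyl group trans to isopropyl and to the C1 formyl group (hydrogen-bonded to the C4 hydroxyl) is the thermodynamic arrangement.

Step 7
Reactants: 9 (1S,2R,3R)-3-hydroxy-1-methyl-3-(propan-2-yl)cyclopentane-1,2-dicarbaldehyde; 10 3-chloro-2-(chloromethyl)prop-1-ene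
Product: 12 (3R,3aS,4S,8aS)-8a-methyl-6-methylidene-3-(propan-2-yl)decahydroazulene-3,4,8-triol (both C10 epimers; C10 is C8 of the azulene name), via chloro homoallylic alcohol 11 (not isolated)
Conditions: In powder (3 equiv), NaI (0.5 equiv), THF/H2O 1:1, 0.02 M, rt; 10 (1.1 equiv) added slowly
Reagents that add atoms: none
Why: Iodide exchange turns 10 into the allylic iodide, indium inserts, and the allylindium adds to the C6 aldehyde while indium bridges the free C4 hydroxyl and the C6 carbonyl oxygen in a six-membered chelate; the remaining allylic chloride of 11 is then metalated in the same way and the second allylindium forms C9–C10 at the neopentyl aldehyde. The closest known reaction type is the aqueous indium Barbier bis-allylation of dicarbonyl compounds with 2-(halomethyl)allyl halides (trimethylenemethane dianion equivalents) to methylenecycloalkanediols, combined with chelation-controlled allylindium addition to β-hydroxy aldehydes in water. The seven-membered ring closes by 7-exo-trig attack on the C10 carbonyl and is trans-fused because C6 and C10 are already trans on the cyclopentane. C6 is set (S) by the chelate, the allyl group entering from the carbonyl face next to H5 and away from quaternary C1; C10 forms as both epimers, which does not matter because it is oxidised in step 8. If C10 reacts first, closure at C6 should place the indium-bound O6 pseudo-equatorial, away from the angular methyl, which is the same C6 configuration, so the symmetric reagent should give one ring and one C6 epimer in either order. The step needs facial selectivity at C6, secured by the free C4 hydroxyl and the water-rich medium, and ring closure in preference to a second intermolecular allylation, secured by high dilution and slow addition of a slight excess of 10.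

Step 8
Reactants: 12 (3R,3aS,4S,8aS)-8a-methyl-6-methylidene-3-(propan-2-yl)decahydroazulene-3,4,8-triol
Product: 15 O4,O6-phenylboronate of (3R,3aS,4S,8aS)-3,4-dihydroxy-6,8a-dimethyl-3-(propan-2-yl)-2,3,3a,4,5,8a-hexahydroazulen-8(1H)-one, via triol phenylboronate 13 (not isolated), via exo-methylene ketone boronate 14 (not isolated)
Conditions: PhB(OH)2 (1.05 equiv), 4 Å MS, CH2Cl2, rt; then Dess–Martin periodinane, NaHCO3, 0 °C → rt, aq. Na2S2O3/NaHCO3 wash; then DBU (cat.), CH2Cl2, 0 °C
Reagents that add atoms: phenylboronic acid OB(O)c1ccccc1
Why: Phenylboronic acid condenses only with the 1,3-diol (O4/O6) to a six-membered boronate, which leaves the C10 carbinol as the sole alcohol for Dess–Martin oxidation, and base-catalysed enolisation then moves the exocyclic alkene into conjugation (β,γ- to α,β-enone isomerisation); both C10 epimers converge on one ketone and no stereocentre is touched.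

Step 9
Reactants: 15 O4,O6-phenylboronate of the dihydroxy enone
Product: 16 (3R,3aS,4S,8aS)-3,4-dihydroxy-6,8a-dimethyl-3-(propan-2-yl)-2,3,3a,4,5,8a-hexahydroazulen-8(1H)-one
Conditions: 30% H2O2, pH 7 phosphate buffer, THF/MeOH, 0 °C
Reagents that add atoms: none
Why: Oxidative cleavage of the boron–aryl bond with buffered hydrogen peroxide, as in a boron aldol work-up, should free the diol, and at pH 7 and 0 °C the β,β-disubstituted enone is not expected to undergo nucleophilic epoxidation.

Step 10
Reactants: 16 the dihydroxy enone; 17 3,4,5-trimethoxybenzoyl chloride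
Product: 18 (3R,3aS,4S,8aS)-3-hydroxy-6,8a-dimethyl-8-oxo-3-(propan-2-yl)-1,2,3,3a,4,5,8,8a-octahydroazulen-4-yl 3,4,5-trimethoxybenzoate
Conditions: DMAP, pyridine, CH2Cl2, 0 °C → rt
Reagents that add atoms: none
Why: DMAP-catalysed acylation (nucleophilic catalysis) esterifies the only secondary hydroxyl while the tertiary C4 hydroxyl stays inert, and the weakly basic medium should avoid vinylogous β-elimination of the new ester from the enone.

**Compound list**

1 | 2,2-dimethoxyacetaldehyde | COC(OC)C=O | starting material
2 | methyl vinyl ketone (but-3-en-2-one) | C=CC(C)=O | starting material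
3 | 1,1-dimethoxyhexane-2,5-dione | COC(OC)C(=O)CCC(C)=O | intermediate
4 | 3-(dimethoxymethyl)cyclopent-2-en-1-one | COC(OC)C1=CC(=O)CC1 | intermediate
5 | dimethylaluminium C4–C5 enolate of (S)-3-(dimethoxymethyl)-3-methylcyclopentanone (not isolated) | COC(OC)[C@@]1(C)CCC(O[Al](C)C)=C1 | intermediate
6 | (S)-{[3-(dimethoxymethyl)-3-methylcyclopent-1-en-1-yl]oxy}triethylsilane | COC(OC)[C@@]1(C)CCC(O[Si](CC)(CC)CC)=C1 | intermediate
7 | (2S,3S)-2,3-bis(dimethoxymethyl)-3-methylcyclopentan-1-one (acetal groups trans) | COC(OC)[C@@]1(C)CCC(=O)[C@@H]1C(OC)OC | intermediate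
8 | (1R,2R,3S)-2,3-bis(dimethoxymethyl)-3-methyl-1-(propan-2-yl)cyclopentan-1-ol (OH cis to the C5 acetal) | COC(OC)[C@@]1(C)CC[C@@](O)(C(C)C)[C@@H]1C(OC)OC | intermediate
9 | (1S,2R,3R)-3-hydroxy-1-methyl-3-(propan-2-yl)cyclopentane-1,2-dicarbaldehyde (trans dialdehyde, OH cis to the C6 formyl) | O=C[C@@]1(C)CC[C@@](O)(C(C)C)[C@@H]1C=O | intermediate
10 | 3-chloro-2-(chloromethyl)prop-1-ene | C=C(CCl)CCl | starting material
11 | chloro homoallylic alcohol: 9 allylated at C6 with a 2-(chloromethyl)allyl group, (S) at C6, C10 aldehyde intact (not isolated) | O=C[C@@]1(C)CC[C@@](O)(C(C)C)[C@@H]1[C@@H](O)CC(=C)CCl | intermediate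
12 | (3R,3aS,4S,8aS)-8a-methyl-6-methylidene-3-(propan-2-yl)decahydroazulene-3,4,8-triol, both C10 epimers | O[C@H]1CC(=C)CC(O)[C@@]2(C)CC[C@@](O)(C(C)C)[C@H]12 | intermediate
13 | O4,O6-phenylboronate of triol 12, C10 carbinol free (not isolated) | OC1CC(=C)C[C@@H]2OB(c3ccccc3)O[C@@]4(C(C)C)CC[C@@]1(C)[C@@H]24 | intermediate
14 | O4,O6-phenylboronate of the C10 ketone with exocyclic C8 methylene (not isolated) | O=C1CC(=C)C[C@@H]2OB(c3ccccc3)O[C@@]4(C(C)C)CC[C@@]1(C)[C@@H]24 | intermediate
15 | O4,O6-phenylboronate of the conjugated C8=C9 enone | O=C1C=C(C)C[C@@H]2OB(c3ccccc3)O[C@@]4(C(C)C)CC[C@@]1(C)[C@@H]24 | intermediate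
16 | (3R,3aS,4S,8aS)-3,4-dihydroxy-6,8a-dimethyl-3-(propan-2-yl)-2,3,3a,4,5,8a-hexahydroazulen-8(1H)-one | O[C@H]1CC(C)=CC(=O)[C@@]2(C)CC[C@@](O)(C(C)C)[C@H]12 | intermediate
17 | 3,4,5-trimethoxybenzoyl chloride | COc1cc(C(=O)Cl)cc(OC)c1OC | starting material
18 | (3R,3aS,4S,8aS)-3-hydroxy-6,8a-dimethyl-8-oxo-3-(propan-2-yl)-1,2,3,3a,4,5,8,8a-octahydroazulen-4-yl 3,4,5-trimethoxybenzoate | COc1cc(C(=O)O[C@H]2CC(C)=CC(=O)[C@@]3(C)CC[C@@](O)(C(C)C)[C@H]23)cc(OC)c1OC | target

**Step count and risks**

Total step count: 10. Longest linear sequence: 10 steps (1 and 2 to 18).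

Steps most likely to fail:

Step 7. The second allylindium may be protonated by water, or captured by a second molecule of reagent, before it reaches the hindered C10 aldehyde, so that open-chain methallyl or bis-allyl products form in place of the ring; facial selectivity at C6 may also fall if addition escapes the chelate. The fallback separates the two bond formations and sets out from 9. Indium-mediated, chelation-controlled allylation in THF/H2O with [2-(bromomethyl)prop-2-en-1-yl]trimethylsilane forms C6–C7 and gives the allylsilane mono-adduct F1, whose allylsilane is stable to water. An intramolecular Hosomi–Sakurai reaction (BF3·OEt2, CH2Cl2, −78 °C) then forms C9–C10 and closes the seven-membered ring, coming back to the route at 12.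

Step 3. Enantioselectivity may be low or the addition slow with the acetal-bearing β-substituent, and the aluminium or silyl Lewis acid may ionise the acetal. The fallback sets the quaternary centre by substrate control and sets out from 4. CBS reduction gives (S)-3-(dimethoxymethyl)cyclopent-2-en-1-ol F2. Hydroxyl-directed Simmons–Smith cyclopropanation (Et2Zn, CH2I2) gives the cis cyclopropyl carbinol F3. Dess–Martin oxidation gives the bicyclo[3.1.0]hexan-2-one F4. Li/NH3 then cleaves the external cyclopropane bond, whose CH2 becomes the C1 methyl, and the regiodefined lithium enolate is silylated with Et3SiCl/Et3N, coming back to the route at 6.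

Step 5. Enolisation or β-hydride reduction of the hindered ketone may outrun addition of the secondary organometallic, and facial selectivity may erode. The fallback sets out from 7 and uses a smaller sp2 nucleophile that has no β-hydride: 2-propenylmagnesium bromide with CeCl3 gives the isopropenyl carbinol F5, and hydrogenation (H2, Pd/C, EtOAc) saturates the alkene, coming back to the route at 8.

**Further compounds**

F1 | step 7 | allylsilane mono-adduct: 9 allylated at C6 with a 2-[(trimethylsilyl)methyl]allyl group, (S) at C6, C10 aldehyde intact | O=C[C@@]1(C)CC[C@@](O)(C(C)C)[C@@H]1[C@@H](O)CC(=C)C[Si](C)(C)C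
F2 | step 3 | (S)-3-(dimethoxymethyl)cyclopent-2-en-1-ol | COC(OC)C1=C[C@@H](O)CC1
F3 | step 3 | 5-(dimethoxymethyl)bicyclo[3.1.0]hexan-2-ol, cyclopropane cis to the hydroxyl | COC(OC)[C@]12C[C@H]1[C@@H](O)CC2
F4 | step 3 | 5-(dimethoxymethyl)bicyclo[3.1.0]hexan-2-one | COC(OC)[C@]12C[C@H]1C(=O)CC2
F5 | step 5 | 2,3-bis(dimethoxymethyl)-3-methyl-1-(prop-1-en-2-yl)cyclopentan-1-ol, configured as 8 | COC(OC)[C@@]1(C)CC[C@@](O)(C(C)=C)[C@@H]1C(OC)OC
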